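**Strategy.** Everything rests on forming the cyclohexene ring last. That ring (C1'–C6') is 1,4-disubstituted: the stereocentre C1' bears chain carbon C2, and the C3'=C4' alkene bears the methyl on C4'. This is the para Diels–Alder pattern of isoprene and a vinyl ketone with its carbonyl at C2. A single catalytic enantioselective [4+2] cycloaddition therefore forms C1'–C2' and C5'–C6', closes the ring and sets C1' as R. Its precursor is the open-chain C2 vinyl ketone, which already holds the (Z)-C5=C6 alkene, the C10, C14 and C18 centres and C13 masked as a silyl ether. Methylenation at C2 and unmasking of C13 follow.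

Key step: step 13

Remark: chain carbons keep the target numbering (C1 exocyclic methylene to C22, ring C1'–C6') in every intermediate; the spatial arrangement at C10, C14 and C18 is never touched, although formal descriptors change with the substituents.
Assumption: (S)-citronellyl bromide is bought; otherwise it is one step from (S)-citronellol (CBr4, PPh3).
Assumption: the (2S,5S) catalyst is taken to expose the Si face of C1'; a trial with ethyl vinyl ketone and isoprene should confirm this before step 13, and the (2R,5R) antipode is used if the sense is opposite.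

Step 1
Reactants: 1 (S)-3-bromo-2-methylpropan-1-ol
Product: 2 (S)-benzyl 3-bromo-2-methylpropyl ether
Conditions: BnOC(=NH)CCl3, TfOH (cat.), cyclohexane–CH2Cl2, 0 °C → rt
Reagents that add atoms: benzyl 2,2,2-trichloroacetimidate, N=C(OCc1ccccc1)C(Cl)(Cl)Cl
Why: Acid-catalysed O-benzylation with the trichloroacetimidate needs no base, so the bromohydrin cannot close to an oxetane and the future C14 centre is not involved.

Step 2
Reactants: 2 (S)-benzyl 3-bromo-2-methylpropyl ether; 3 (S)-citronellyl bromide
Product: 5 benzyl (2R,6R)-2,6,10-trimethylundec-9-enyl ether, via Grignard reagent 4 (not isolated)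
Conditions: Mg, THF, reflux; then 3, Li2CuCl4 (3 mol %), THF, −10 °C → rt
Reagents that add atoms: none
Why: Copper-catalysed Grignard–alkyl bromide cross-coupling (Kochi coupling) joins C15 to C16 between a primary Grignard reagent and an unhindered primary bromide, and neither the C14 nor the C18 centre takes part.

Step 3
Reactants: 5 benzyl (2R,6R)-2,6,10-trimethylundec-9-enyl ether
Product: 6 (2R,6S)-2,6,10-trimethylundecan-1-ol
Conditions: H2 (1 atm), 10 % Pd/C, EtOH, rt
Reagents that add atoms: none
Why: Catalytic hydrogenation saturates the C21=C22 alkene and hydrogenolyses the benzyl ether in the same operation, without touching C14 or C18.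

Step 4
Reactants: 6 (2R,6S)-2,6,10-trimethylundecan-1-ol
Product: 7 (2R,6S)-2,6,10-trimethylundecanal
Conditions: Dess–Martin periodinane, NaHCO3, CH2Cl2, 0 °C → rt; crude product used at once
Reagents that add atoms: none
Why: Buffered Dess–Martin oxidation stops at the aldehyde under near-neutral conditions, which should keep the enolisable C14 centre intact when the aldehyde is not stored.

Step 5
Reactants: 7 (2R,6S)-2,6,10-trimethylundecanal; 8 (R)-citronellyl bromide
Product: 10 (6R,9RS,10R,14S)-2,6,10,14,18-pentamethylnonadec-2-en-9-ol, via citronellylmagnesium bromide 9 (not isolated)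
Conditions: Mg, THF, rt; then 7, THF, −78 → 0 °C; aq. NH4Cl
Reagents that add atoms: none
Why: Grignard addition to the aldehyde forms C12–C13 faster than enolisation at low temperature; the new C13 carbinol centre is left uncontrolled on purpose, because both epimers converge on the ketone in step 16.

Step 6
Reactants: 10 (6R,9RS,10R,14S)-2,6,10,14,18-pentamethylnonadec-2-en-9-ol
Product: 11 triisopropylsilyl ether of 10
Conditions: TIPSOTf, 2,6-lutidine, CH2Cl2, 0 °C → rt
Reagents that add atoms: triisopropylsilyl trifluoromethanesulfonate, CC(C)[Si](C(C)C)(C(C)C)OS(=O)(=O)C(F)(F)F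
Why: Silylation of a hindered secondary alcohol with a silyl triflate and a non-nucleophilic base is reliable, and this ether withstands the organolithium, Grignard, aqueous acid and titanium reagents that follow.

Step 7
Reactants: 11 triisopropylsilyl ether of 10
Product: 13 (4R,7RS,8R,12S)-4,8,12,16-tetramethyl-7-(triisopropylsilyloxy)heptadecan-1-ol (C7 alcohol), via ozonide 12 (not isolated)
Conditions: O3, CH2Cl2, −78 °C; then NaBH4, MeOH, −78 °C → rt
Reagents that add atoms: ozone, [O-][O+]=O
Why: Ozonolysis of the only alkene with reductive borohydride work-up cleaves C7=CMe2 and delivers the C7 primary alcohol directly, the silyl ether and the saturated chain being inert.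

Step 8
Reactants: 13 C7 alcohol
Product: 14 C7 iodide (1-iodo-4,8,12,16-tetramethyl-7-(triisopropylsilyloxy)heptadecane)
Conditions: I2, PPh3, imidazole, CH2Cl2, 0 °C → rt
Reagents that add atoms: iodine, II
Why: Appel-type iodination converts the unhindered primary alcohol into the iodide by SN2 displacement of the oxyphosphonium group and leaves the silyl ether alone.

Step 9
Reactants: 15 methyl 4-oxobutanoate
Product: 16 methyl (Z)-5-iodohex-4-enoate
Conditions: EtPPh3I, n-BuLi, THF, 0 °C; I2, −78 °C; NaN(SiMe3)2, −20 °C; then 15, −78 → −20 °C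
Reagents that add atoms: ethyltriphenylphosphonium iodide, CC[P+](c1ccccc1)(c1ccccc1)c1ccccc1.[I-]; iodine, II
Why: Wittig olefination with the α-iodoethylidene ylide (Stork–Zhao-type iodo-olefination) is the established way to (Z)-2-iodo-2-alkenes from aliphatic aldehydes, so the C5=C6 geometry is fixed here with iodine cis to C4, and the ester tolerates the ylide at low temperature.

Step 10
Reactants: 16 methyl (Z)-5-iodohex-4-enoate
Product: 17 (Z)-5-iodo-N-methoxy-N-methylhex-4-enamide
Conditions: MeNHOMe·HCl, AlMe3, CH2Cl2, 0 °C → rt; aq. HCl work-up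
Reagents that add atoms: N,O-dimethylhydroxylamine hydrochloride, CNOC.Cl
Why: Aminolysis of the ester by the aluminium amide (Weinreb amidation) is a standard, high-yielding reaction that does not affect the vinyl iodide or its geometry.

Step 11
Reactants: 14 C7 iodide; 17 (Z)-5-iodo-N-methoxy-N-methylhex-4-enamide
Product: 20 (Z)-Weinreb amide of the full C2–C22 chain, via alkyllithium 18 (not isolated), via borate complex 19 (not isolated)
Conditions: 14, t-BuLi (2.1 equiv), Et2O, −78 °C; B-methoxy-9-BBN, THF, −78 °C → rt; then 17, PdCl2(dppf)·CH2Cl2 (5 mol %), aq. K3PO4, DMF, rt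
Reagents that add atoms: none
Why: Iodine–lithium exchange, trapping with B-methoxy-9-BBN and palladium-catalysed B-alkyl Suzuki–Miyaura coupling of the borate with the vinyl iodide form C6–C7 with retention of alkene geometry, giving the (Z)-trisubstituted C5=C6 alkene, and the Weinreb amide and silyl ether tolerate these conditions.

Step 12
Reactants: 20 (Z)-Weinreb amide of the full C2–C22 chain
Product: 22 C2 vinyl ketone (C13 triisopropylsilyl ether; both C13 epimers), via tetrahedral magnesium adduct 21 (not isolated)
Conditions: CH2=CHMgBr, THF, −20 → 0 °C; inverse quench into cold 1 M HCl–Et2O; trace BHT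
Reagents that add atoms: vinylmagnesium bromide, C=C[Mg]Br
Why: Acyl substitution of a Weinreb amide by a Grignard reagent stops at the ketone because chelate 21 survives until the acidic inverse quench, which also protonates the released amine and so suppresses its conjugate addition to the enone.

Step 13
Reactants: 22 C2 vinyl ketone; 23 isoprene
Product: 26 (R)-4-methylcyclohex-3-enyl ketone (carbonyl C2; C13 triisopropylsilyl ether), via dienophile iminium ion 24 (not isolated), via cycloadduct iminium ion 25 (not isolated)
Conditions: 23 (10 equiv), (2S,5S)-5-benzyl-3-methyl-2-(5-methylfuran-2-yl)imidazolidin-4-one·HClO4 (20 mol %), H2O–EtOH, 0 °C, sealed flask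
Reagents that add atoms: none
Why: Condensation of 22 with the amine salt gives iminium ion 24, whose lowered LUMO lets isoprene add at 0 °C in a concerted, asynchronous [4+2] cycloaddition, and hydrolysis of 25 releases 26 and the catalyst; the closest known reaction type is the imidazolidinone-catalysed Diels–Alder reaction of simple alkyl vinyl ketones with acyclic dienes. The cyclohexene ring closes in an intermolecular suprafacial [4π+2π] mode, both ring bonds (C1'–C2' and C5'–C6') being made in this one step. The only new stereocentre, C1', is controlled by the catalyst: its cis benzyl and furyl groups cover one face of the iminium π-system, so the diene should reach the Si face of C1' and give R. Para regioselectivity is required and is secured by the 2-methyl group of isoprene, which places the larger HOMO coefficient on C5', the terminus that bonds to the β-carbon C6'. Chemoselectivity is secured by the substrate: the isolated (Z)-C5=C6 alkene is neither a dienophile nor a competent nucleophile for this iminium ion, the hindered silyl ether tolerates the weakly acidic aqueous medium, and a linear alkyl group on the carbonyl is the substitution this catalysis handles best. The remote C10, C13, C14 and C18 centres neither direct the addition nor are affected by it.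

Step 14
Reactants: 26 (R)-4-methylcyclohex-3-enyl ketone
Product: 27 C2 methylene compound (1,1-disubstituted alkene C1=C2; C13 triisopropylsilyl ether)
Conditions: Cp2TiMe2 (3 equiv), toluene, 70 °C, dark
Reagents that add atoms: dimethyltitanocene, C[Ti](C)(C1C=CC=C1)C1C=CC=C1
Why: Petasis methylenation through thermally generated Cp2Ti=CH2 is non-basic, so the enolisable C1' centre next to the ketone should keep its configuration while the silyl ether and the trisubstituted alkenes stay untouched.

Step 15
Reactants: 27 C2 methylene compound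
Product: 28 C13 alcohol (both C13 epimers)
Conditions: Bu4NF, THF, 50 °C
Reagents that add atoms: none
Why: Fluoride-induced Si–O cleavage removes the hindered silyl ether on warming, and the substrate carries no base-sensitive group at this stage.

Step 16
Reactants: 28 C13 alcohol
Product: 29 target ketone CNP0272027.1
Conditions: Dess–Martin periodinane, NaHCO3, CH2Cl2, 0 °C → rt
Reagents that add atoms: none
Why: Buffered Dess–Martin oxidation of the secondary alcohol gives the C13 ketone without acid or base strong enough to epimerise C14 or to move the alkenes, and it merges both C13 epimers into one compound.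

**Compound list**

1 | (S)-3-bromo-2-methylpropan-1-ol | C[C@@H](CO)CBr | starting material
2 | (S)-benzyl 3-bromo-2-methylpropyl ether | C[C@@H](COCc1ccccc1)CBr | intermediate
3 | (S)-citronellyl bromide, (S)-8-bromo-2,6-dimethyloct-2-ene | C[C@@H](CCC=C(C)C)CCBr | starting material
4 | [(S)-3-(benzyloxy)-2-methylpropyl]magnesium bromide | C[C@@H](COCc1ccccc1)C[Mg]Br | intermediate
5 | benzyl (2R,6R)-2,6,10-trimethylundec-9-enyl ether (C13–C22 unit) | c1ccccc1COC[C@H](C)CCC[C@@H](C)CCC=C(C)C | intermediate
6 | (2R,6S)-2,6,10-trimethylundecan-1-ol | OC[C@H](C)CCC[C@@H](C)CCCC(C)C | intermediate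
7 | (2R,6S)-2,6,10-trimethylundecanal (C13 aldehyde) | O=C[C@H](C)CCC[C@@H](C)CCCC(C)C | intermediate
8 | (R)-citronellyl bromide, (R)-8-bromo-2,6-dimethyloct-2-ene | C[C@H](CCC=C(C)C)CCBr | starting material
9 | (R)-citronellylmagnesium bromide | C[C@H](CCC=C(C)C)CC[Mg]Br | intermediate
10 | (6R,9RS,10R,14S)-2,6,10,14,18-pentamethylnonadec-2-en-9-ol (C13 carbinol, both epimers) | CC(C)=CCC[C@@H](C)CCC(O)[C@H](C)CCC[C@@H](C)CCCC(C)C | intermediate
11 | triisopropylsilyl ether of 10 | CC(C)=CCC[C@@H](C)CCC(O[Si](C(C)C)(C(C)C)C(C)C)[C@H](C)CCC[C@@H](C)CCCC(C)C | intermediate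
12 | ozonide of 11 (3,3-dimethyl-1,2,4-trioxolane at C7) | CC1(C)OOC(CC[C@@H](C)CCC(O[Si](C(C)C)(C(C)C)C(C)C)[C@H](C)CCC[C@@H](C)CCCC(C)C)O1 | intermediate
13 | (4R,7RS,8R,12S)-4,8,12,16-tetramethyl-7-(triisopropylsilyloxy)heptadecan-1-ol (C7 alcohol) | OCCC[C@@H](C)CCC(O[Si](C(C)C)(C(C)C)C(C)C)[C@H](C)CCC[C@@H](C)CCCC(C)C | intermediate
14 | C7 iodide, 1-iodo-4,8,12,16-tetramethyl-7-(triisopropylsilyloxy)heptadecane (configuration as in 13) | ICCC[C@@H](C)CCC(O[Si](C(C)C)(C(C)C)C(C)C)[C@H](C)CCC[C@@H](C)CCCC(C)C | intermediate
15 | methyl 4-oxobutanoate | COC(=O)CCC=O | starting material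
16 | methyl (Z)-5-iodohex-4-enoate | COC(=O)CC/C=C(/C)I | intermediate
17 | (Z)-5-iodo-N-methoxy-N-methylhex-4-enamide | CON(C)C(=O)CC/C=C(/C)I | intermediate
18 | C7 alkyllithium from 14 | [Li]CCC[C@@H](C)CCC(O[Si](C(C)C)(C(C)C)C(C)C)[C@H](C)CCC[C@@H](C)CCCC(C)C | intermediate
19 | lithium B-(C7-alkyl)-B-methoxy-9-borabicyclo[3.3.1]nonane borate | [Li+].CO[B-]1(CCC[C@@H](C)CCC(O[Si](C(C)C)(C(C)C)C(C)C)[C@H](C)CCC[C@@H](C)CCCC(C)C)C2CCCC1CCC2 | intermediate
20 | (Z)-N-methoxy-N-methyl amide of the C2–C22 chain (C5=C6 Z; C13 silyl ether) | CON(C)C(=O)CC/C=C(/C)CCC[C@@H](C)CCC(O[Si](C(C)C)(C(C)C)C(C)C)[C@H](C)CCC[C@@H](C)CCCC(C)C | intermediate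
21 | bromomagnesium alkoxide of the C2 N-methoxy-N-methyl hemiaminal | C=CC(O[Mg]Br)(N(C)OC)CC/C=C(/C)CCC[C@@H](C)CCC(O[Si](C(C)C)(C(C)C)C(C)C)[C@H](C)CCC[C@@H](C)CCCC(C)C | intermediate
22 | C2 vinyl ketone (C5=C6 Z; C13 silyl ether, both epimers) | C=CC(=O)CC/C=C(/C)CCC[C@@H](C)CCC(O[Si](C(C)C)(C(C)C)C(C)C)[C@H](C)CCC[C@@H](C)CCCC(C)C | intermediate
23 | isoprene | C=CC(C)=C | starting material
24 | iminium perchlorate of 22 with the (2S,5S)-imidazolidinone (C=N geometry not specified) | C=CC(CC/C=C(/C)CCC[C@@H](C)CCC(O[Si](C(C)C)(C(C)C)C(C)C)[C@H](C)CCC[C@@H](C)CCCC(C)C)=[N+]1[C@@H](Cc2ccccc2)C(=O)N(C)[C@H]1c1ccc(C)o1.[O-]Cl(=O)(=O)=O | intermediate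
25 | iminium perchlorate of cycloadduct 26 with the same imidazolidinone | C(CC/C=C(/C)CCC[C@@H](C)CCC(O[Si](C(C)C)(C(C)C)C(C)C)[C@H](C)CCC[C@@H](C)CCCC(C)C)(=[N+]2[C@@H](Cc3ccccc3)C(=O)N(C)[C@H]2c2ccc(C)o2)[C@H]1CC=C(C)CC1.[O-]Cl(=O)(=O)=O | intermediate
26 | (R)-4-methylcyclohex-3-enyl ketone (carbonyl C2; C13 silyl ether) | O=C(CC/C=C(/C)CCC[C@@H](C)CCC(O[Si](C(C)C)(C(C)C)C(C)C)[C@H](C)CCC[C@@H](C)CCCC(C)C)[C@H]1CC=C(C)CC1 | intermediate
27 | C2 methylene compound (C1=C2; C13 silyl ether) | C=C(CC/C=C(/C)CCC[C@@H](C)CCC(O[Si](C(C)C)(C(C)C)C(C)C)[C@H](C)CCC[C@@H](C)CCCC(C)C)[C@H]1CC=C(C)CC1 | intermediate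
28 | C13 alcohol (both C13 epimers) | C=C(CC/C=C(/C)CCC[C@@H](C)CCC(O)[C@H](C)CCC[C@@H](C)CCCC(C)C)[C@H]1CC=C(C)CC1 | intermediate
29 | CNP0272027.1, (5Z,10R,14R,18S)-6,10,14,18,22-pentamethyl-2-[(1R)-4-methylcyclohex-3-en-1-yl]tricosa-1,5-dien-13-one (route numbering) | C=C(CC/C=C(/C)CCC[C@@H](C)CCC(=O)[C@H](C)CCC[C@@H](C)CCCC(C)C)[C@H]1CC=C(C)CC1 | target

**Step count.** Total: 16 steps. Longest linear sequence: 14 steps (steps 1–8 and 11–16); steps 9 and 10 form the short branch.

**Steps most likely to fail**

Step 13. The lipophilic ketone may form its iminium ion slowly in the aqueous medium, so that polymerisation of the enone competes, and face selectivity at C1' may fall short because it cannot be reinforced by the remote centres. The fallback gives up the cycloaddition and takes the ring and C1' from the chiral pool. It sets out from iodide 14, which is converted into borate 19 as in step 11. Borate 19 is coupled under the same palladium conditions with (Z)-3-iodobut-2-en-1-ol F1 (from but-2-yn-1-ol by NaAlH2(OCH2CH2OMe)2 reduction and iodination) to give the (Z)-allylic alcohol F2. CBr4 and PPh3 convert this into the (Z)-allylic bromide F3. (R)-Limonene is metalated at its isopropenyl methyl group with n-BuLi and TMEDA to 10-lithio-(R)-limonene F4, whose alkylation by F3 forms C3–C4. The fallback comes back to the route at 27, bypassing steps 11 to 14.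

Step 11. Incomplete iodine–lithium exchange or borate formation, or slow transmetalation, would lead to protonolysis of the organometallic and loss of the C7–C22 material. The fallback replaces the lithium–boron sequence by a Negishi coupling. It sets out from iodide 14, into which zinc is inserted directly (Zn dust, LiCl, THF, 40 °C) to give the alkylzinc iodide F5. This is coupled with vinyl iodide 17 (Pd(OAc)2, SPhos, THF–NMP, rt) and comes back to the route at 20.

Step 12. During the quench the released N,O-dimethylhydroxylamine can add to the enone in a conjugate fashion, and the enone can polymerise. The fallback avoids releasing the amine next to the enone. It sets out from amide 20, which is reduced with i-Bu2AlH (THF, −78 °C) to the C2 aldehyde F6. Addition of CH2=CHMgBr gives the C2 allylic alcohol F7 (both C2 epimers), and oxidation with MnO2 in CH2Cl2 comes back to the route at 22.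

**Further compounds**

F1 | step 13 | (Z)-3-iodobut-2-en-1-ol | C/C(I)=C/CO
F2 | step 13 | (Z)-allylic alcohol of the C4–C22 chain (C4 carbinol; C13 silyl ether) | OC/C=C(/C)CCC[C@@H](C)CCC(O[Si](C(C)C)(C(C)C)C(C)C)[C@H](C)CCC[C@@H](C)CCCC(C)C
F3 | step 13 | (Z)-allylic bromide of the C4–C22 chain (C13 silyl ether) | BrC/C=C(/C)CCC[C@@H](C)CCC(O[Si](C(C)C)(C(C)C)C(C)C)[C@H](C)CCC[C@@H](C)CCCC(C)C
F4 | step 13 | 10-lithio-(R)-limonene | [Li]CC(=C)[C@H]1CC=C(C)CC1
F5 | step 11 | C7 alkylzinc iodide from 14 | I[Zn]CCC[C@@H](C)CCC(O[Si](C(C)C)(C(C)C)C(C)C)[C@H](C)CCC[C@@H](C)CCCC(C)C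
F6 | step 12 | C2 aldehyde of the C2–C22 chain (C5=C6 Z; C13 silyl ether) | O=CCC/C=C(/C)CCC[C@@H](C)CCC(O[Si](C(C)C)(C(C)C)C(C)C)[C@H](C)CCC[C@@H](C)CCCC(C)C
F7 | step 12 | C2 allylic alcohol (both C2 epimers; C13 silyl ether) | C=CC(O)CC/C=C(/C)CCC[C@@H](C)CCC(O[Si](C(C)C)(C(C)C)C(C)C)[C@H](C)CCC[C@@H](C)CCCC(C)C
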